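Labdane numbering is used: the lactone ring is O–C15(=O)–C14H=C13–C16H2. The butenolide is closed last, from a temporary ring. The terminal alkyne of the finished cis-decalin (future C13 and C16) is cyclopropenated with tert-butyl diazoacetate, which brings C14 and C15. Monovalent gold then cleaves the cyclopropene bond C14–C16 and the ester carbonyl oxygen captures the carbenoid carbon C16: one operation forms the lactone O–C16H2 bond, sets the C13=C14 double bond and expels isobutene. The step exploits the contiguous three-carbon unit C14–C13–C16 of the lactone ring, which maps onto a cyclopropene. The decalin (rings A and B) comes from an enantioselective quinone Diels–Alder reaction.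

Key step: step 14

Remark on the structure: ring A = C1–C5 and C10, ring B = C5–C10; C18 and C19 sit on C4, C20 on C10, C17 on C8, the side chain is C11–C12; β is the face of the C10 methyl group. Read this way, the target is cis-fused (5β-H, 10β-CH3) with 2α-OH, 6α-OH, 4α-CH3 (C18) and 4β-CH2OAc (C19).

Assumption: the (R)-configured oxazaborolidinium catalyst of step 2 is taken to give the enantiomer drawn for 4, as its usual pre-transition-state model suggests; the mirror-image catalyst is equally available.

Step 1
Reactants: 1 (E)-pent-3-en-2-one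
Product: 2 (E)-triisopropyl(penta-1,3-dien-2-yloxy)silane
Conditions: LiN(i-Pr)2, THF, −78 °C; then i-Pr3SiOTf, −78 → 0 °C
Reagents that add atoms: triisopropylsilyl triflate, CC(C)[Si](C(C)C)(C(C)C)OS(=O)(=O)C(F)(F)F
Why: Kinetic deprotonation of the methyl ketone at its terminal methyl group and O-silylation (silyl enol ether formation) should give the cross-conjugated 2-silyloxy diene, with the E-alkene of 1 carried over unchanged.

Step 2
Reactants: 2 (E)-triisopropyl(penta-1,3-dien-2-yloxy)silane; 3 2,6-dimethyl-1,4-benzoquinone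
Product: 4 cis-fused Diels–Alder adduct (C2=C3 triisopropylsilyl enol ether, 4α-CH3, 5β-H, 10β-CH3; ring B enedione with C6=O, C7=C8 bearing the 8-CH3, C9=O)
Conditions: (R)-o-tolyl-oxazaborolidine from (R)-α,α-diphenylprolinol, activated with Tf2NH (20 mol%), CH2Cl2, −78 °C
Reagents that add atoms: none
Why: Catalytic enantioselective Diels–Alder reaction in which the cationic oxazaborolidine should bind the unhindered, more basic carbonyl flanked by two CH groups (future C6), so that the nucleophilic CH2 terminus of 2 bonds to the methyl-bearing carbon (C10) and the methyl-bearing terminus to C5; suprafacial endo addition sets the cis ring fusion and the 4α-methyl group, and the catalyst sets the absolute configuration.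

Step 3
Reactants: 4 cis-fused Diels–Alder adduct
Product: 5 6α-hydroxy enone (as 4, with C6=O reduced to 6α-OH; C9=O and C7=C8 kept)
Conditions: NaBH4, CeCl3·7H2O, MeOH/CH2Cl2, −78 °C
Reagents that add atoms: none
Why: Luche 1,2-reduction should take the less hindered C6 carbonyl (C9 is flanked by the quaternary C10 and the methylated C8) and deliver hydride from the convex β-face, away from ring A and its 4α-methyl group, which sets the 6α-hydroxyl.

Step 4
Reactants: 5 6α-hydroxy enone
Product: 6 6α-tert-butyldimethylsilyl ether of 5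
Conditions: t-BuMe2SiOTf, 2,6-lutidine, CH2Cl2, 0 °C
Reagents that add atoms: tert-butyldimethylsilyl triflate, CC(C)(C)[Si](C)(C)OS(=O)(=O)C(F)(F)F
Why: Silylation of the secondary alcohol with a silyl triflate and a hindered base; the silyl enol ether and the enone are inert.

Step 5
Reactants: 6 6α-tert-butyldimethylsilyl ether
Product: 8 C9 enol triflate (C8=C9–OTf, C7 now CH2; otherwise as 6), via lithium enolate 7 (not isolated)
Conditions: LiBH(s-Bu)3, THF, −78 °C; then 2-[N,N-bis(trifluoromethylsulfonyl)amino]-5-chloropyridine, −78 → 0 °C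
Reagents that add atoms: 2-[N,N-bis(trifluoromethylsulfonyl)amino]-5-chloropyridine, O=S(=O)(N(c1ccc(Cl)cn1)S(=O)(=O)C(F)(F)F)C(F)(F)F
Why: Conjugate hydride addition of the bulky borohydride to the β-unsubstituted enone gives the C8=C9 lithium enolate regiospecifically, and O-triflation fixes the tetrasubstituted C8=C9 double bond as the enol triflate; no stereocentre is formed.

Step 6
Reactants: 8 C9 enol triflate; 9 (4-bromobut-1-yn-1-yl)trimethylsilane
Product: 11 coupled silylalkyne (C9 carries CH2CH2C≡C–SiMe3; tetrasubstituted C8=C9; ring A as in 4; 6α-OSiMe2t-Bu), via organozinc bromide 10 (not isolated)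
Conditions: Zn dust, I2 (5 mol%), N,N-dimethylacetamide, 80 °C (9 → 10); then 8, Pd(dppf)Cl2 (5 mol%), THF, 60 °C
Reagents that add atoms: zinc, [Zn] (held only in intermediate 10)
Why: Zinc insertion into the primary bromide followed by Negishi sp3–sp2 cross-coupling, in which zerovalent palladium with the wide-bite-angle dppf ligand favours reductive elimination over β-hydride elimination; the silyl enol ether, the silyl ether and the silylalkyne are inert.

Step 7
Reactants: 11 coupled silylalkyne
Product: 12 ring A enone (C2=O, C3=C4 bearing the 4-CH3; rest as 11)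
Conditions: Pd(OAc)2 (1.2 equiv), MeCN, 40 °C
Reagents that add atoms: none
Why: Saegusa–Ito oxidation, in which the divalent palladium enolate formed from the C2=C3 silyl enol ether can undergo β-hydride elimination only toward C4, giving the C3=C4 enone and erasing the C4 stereocentre on purpose.

Step 8
Reactants: 12 ring A enone; 13 (chloromethyl)(isopropoxy)dimethylsilane
Product: 16 C2 ketone with quaternary C4 (4α-CH3, 4β-CH2SiMe2(Oi-Pr); rest as 12), via Grignard reagent 14 (not isolated), via trimethylsilyl enol ether 15 (not isolated)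
Conditions: Mg, THF, rt (13 → 14); then 12, CuI (20 mol%), Me3SiCl, THF, −78 → −20 °C; dilute aqueous citric acid work-up
Reagents that add atoms: magnesium, [Mg] (held only in intermediate 14); chlorotrimethylsilane, C[Si](C)(C)Cl (held only in intermediate 15)
Why: Copper-catalysed, chlorosilane-accelerated conjugate addition of the Tamao hydroxymethyl-anion equivalent creates the C4 quaternary centre; the nucleophile should enter on the β-face, anti to the vicinal C5–C6 bond and its α-silyloxy group (the usual trans addition next to a substituted γ-carbon), which places C19 β and the C18 methyl α.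

Step 9
Reactants: 16 C2 ketone with 4β-CH2SiMe2(Oi-Pr)
Product: 17 19-hydroxy-2-ketone with terminal alkyne (4β-CH2OH, C9–CH2CH2C≡CH, 6α-OSiMe2t-Bu)
Conditions: 30% H2O2, KF, KHCO3, THF/MeOH (1:1), rt
Reagents that add atoms: hydrogen peroxide, OO
Why: Tamao–Fleming oxidation converts the C–Si bond into the C19 hydroxyl (peroxide attack at fluoride-activated silicon, then 1,2-shift of carbon from silicon to oxygen), and the same fluoride/methanol medium should remove the alkynyl trimethylsilyl group.

Step 10
Reactants: 17 19-hydroxy-2-ketone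
Product: 18 2α,19-diol (rest as 17)
Conditions: Me4NBH(OAc)3, MeCN/AcOH (1:1), −20 → 0 °C
Reagents that add atoms: none
Why: Hydroxyl-directed reduction (Evans–Saksena type): the borohydride exchanges an acetate for the β-oriented C19 hydroxyl and should deliver hydride intramolecularly, 1,3-syn across ring A, to the β-face of the C2 carbonyl, which sets the 2α-hydroxyl; ketones without a directing hydroxyl are not reduced by this reagent.

Step 11
Reactants: 18 2α,19-diol
Product: 19 19-acetate with free 2α-OH
Conditions: AcCl (1.1 equiv), 2,4,6-collidine, CH2Cl2, −78 °C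
Reagents that add atoms: acetyl chloride, CC(=O)Cl
Why: Selective acetylation of the primary C19 hydroxyl over the secondary C2 hydroxyl with acetyl chloride and collidine at low temperature.

Step 12
Reactants: 19 19-acetate with free 2α-OH
Product: 20 19-acetate 2α-triethylsilyl ether (terminal alkyne, 6α-OSiMe2t-Bu)
Conditions: Et3SiOTf, 2,6-lutidine, CH2Cl2, −78 → 0 °C
Reagents that add atoms: triethylsilyl triflate, CC[Si](CC)(CC)OS(=O)(=O)C(F)(F)F
Why: Silylation of the remaining secondary alcohol, needed because a free hydroxyl would undergo O–H insertion in step 13.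

Step 13
Reactants: 20 19-acetate 2α-triethylsilyl ether
Product: 21 tert-butyl 2-(2-decalinylethyl)cycloprop-2-ene-1-carboxylate (cyclopropene C13=C16H with C14H–CO2t-Bu; mixture of epimers at C14; decalin as in 20)
Conditions: Rh2(OAc)4 (2 mol%), tert-butyl diazoacetate (slow addition), CH2Cl2, rt
Reagents that add atoms: tert-butyl diazoacetate, CC(C)(C)OC(=O)C=[N+]=[N-]
Why: Dirhodium-carbenoid [2+1] cycloaddition (cyclopropenation) to the terminal alkyne, which is far more reactive than the hindered tetrasubstituted C8=C9 alkene; the new stereocentre at C14 forms as an inconsequential mixture that is destroyed in step 14.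

Step 14
Reactants: 21 cyclopropene tert-butyl ester
Product: 22 bis-silylated butenolide (target with 2α-OSiEt3 and 6α-OSiMe2t-Bu)
Conditions: Ph3PAuNTf2 (5 mol%), CH2Cl2, 0 °C → rt
Reagents that add atoms: none
Why: Cationic monovalent gold adds to the cyclopropene π-bond at its unsubstituted carbon C16 (Markovnikov, tertiary cyclopropyl cation at C13), the strained C14–C16 σ-bond opens to a vinyl gold carbenoid/allyl cation (Au=C16H–C13(R)=C14H–CO2t-Bu), the ester carbonyl oxygen attacks C16, and loss of isobutene with protodeauration at C16 releases the butenolide. The closest known reaction type is the gold-, rhodium- or copper-catalysed ring-opening cycloisomerisation of cycloprop-2-ene-1-carboxylates to furans and 2(5H)-furanones. The five-membered lactone closes by 5-endo attack of the carbonyl oxygen on the carbenoid carbon (equivalent to a 4π electrocyclisation of an oxapentadienyl cation), forming the O–C16 bond while the temporary C14–C16 bond is cleaved. No stereocentre is created, and the C14 stereocentre of the cyclopropene is destroyed, so both epimers converge. The step needs opening toward the C16 carbenoid, secured by the alkyl group on C13 that stabilises the cation there, and chemoselectivity over the tetrasubstituted C8=C9 alkene, secured by the strain-driven reactivity of the cyclopropene toward gold and by the intramolecular ester trap.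

Step 15
Reactants: 22 bis-silylated butenolide
Product: 23 target, 19-acetoxy-2α,6α-dihydroxy-5β-labda-8,13-dien-15,16-olide (cis-fused)
Conditions: HF·pyridine, THF, 0 °C → rt
Reagents that add atoms: none
Why: Fluoride-mediated cleavage of both silyl ethers; the acetate and the butenolide are stable to buffered HF·pyridine.

Compound list

1 | (E)-pent-3-en-2-one | C/C=C/C(C)=O | starting material
2 | (E)-triisopropyl(penta-1,3-dien-2-yloxy)silane | C/C=C/C(=C)O[Si](C(C)C)(C(C)C)C(C)C | intermediate
3 | 2,6-dimethyl-1,4-benzoquinone | CC1=CC(=O)C=C(C)C1=O | starting material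
4 | cis-fused Diels–Alder adduct: C2=C3 triisopropylsilyl enol ether, 4α-CH3, 5β-H, 10β-CH3, ring B enedione (C6=O, C7=C8, C9=O) | C[C@@H]1C=C(O[Si](C(C)C)(C(C)C)C(C)C)C[C@]2(C)C(=O)C(C)=CC(=O)[C@H]12 | intermediate
5 | 6α-hydroxy enone (4 with C6=O reduced to 6α-OH) | C[C@@H]1C=C(O[Si](C(C)C)(C(C)C)C(C)C)C[C@]2(C)C(=O)C(C)=C[C@H](O)[C@H]12 | intermediate
6 | 6α-tert-butyldimethylsilyl ether of 5 | C[C@@H]1C=C(O[Si](C(C)C)(C(C)C)C(C)C)C[C@]2(C)C(=O)C(C)=C[C@H](O[Si](C)(C)C(C)(C)C)[C@H]12 | intermediate
7 | lithium C8=C9 enolate from conjugate reduction of 6 (formed in step 5, not isolated) | C[C@@H]1C=C(O[Si](C(C)C)(C(C)C)C(C)C)C[C@]2(C)C(O[Li])=C(C)C[C@H](O[Si](C)(C)C(C)(C)C)[C@H]12 | intermediate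
8 | C9 enol triflate (C8=C9–OTf, C7H2, 6α-OSiMe2t-Bu, ring A as in 4) | C[C@@H]1C=C(O[Si](C(C)C)(C(C)C)C(C)C)C[C@]2(C)C(OS(=O)(=O)C(F)(F)F)=C(C)C[C@H](O[Si](C)(C)C(C)(C)C)[C@H]12 | intermediate
9 | (4-bromobut-1-yn-1-yl)trimethylsilane | C[Si](C)(C)C#CCCBr | starting material
10 | [4-(trimethylsilyl)but-3-yn-1-yl]zinc bromide (formed in step 6, not isolated) | C[Si](C)(C)C#CCC[Zn]Br | intermediate
11 | coupled silylalkyne: C9–CH2CH2C≡C–SiMe3, C8=C9, C2=C3 silyl enol ether, 4α-CH3, 6α-OSiMe2t-Bu | C[C@@H]1C=C(O[Si](C(C)C)(C(C)C)C(C)C)C[C@]2(C)C(CCC#C[Si](C)(C)C)=C(C)C[C@H](O[Si](C)(C)C(C)(C)C)[C@H]12 | intermediate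
12 | ring A enone: C2=O, C3=C4 with 4-CH3; rest as 11 | CC1=CC(=O)C[C@]2(C)C(CCC#C[Si](C)(C)C)=C(C)C[C@H](O[Si](C)(C)C(C)(C)C)[C@H]12 | intermediate
13 | (chloromethyl)(isopropoxy)dimethylsilane | CC(C)O[Si](C)(C)CCl | starting material
14 | [(isopropoxydimethylsilyl)methyl]magnesium chloride (formed in step 8, not isolated) | CC(C)O[Si](C)(C)C[Mg]Cl | intermediate
15 | C2=C3 trimethylsilyl enol ether of 16 (formed in step 8, not isolated) | CC(C)O[Si](C)(C)C[C@@]1(C)C=C(O[Si](C)(C)C)C[C@]2(C)C(CCC#C[Si](C)(C)C)=C(C)C[C@H](O[Si](C)(C)C(C)(C)C)[C@H]12 | intermediate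
16 | C2 ketone with quaternary C4: 4α-CH3, 4β-CH2SiMe2(Oi-Pr); rest as 12 | CC(C)O[Si](C)(C)C[C@@]1(C)CC(=O)C[C@]2(C)C(CCC#C[Si](C)(C)C)=C(C)C[C@H](O[Si](C)(C)C(C)(C)C)[C@H]12 | intermediate
17 | 19-hydroxy-2-ketone with terminal alkyne (4β-CH2OH, 6α-OSiMe2t-Bu) | OC[C@@]1(C)CC(=O)C[C@]2(C)C(CCC#C)=C(C)C[C@H](O[Si](C)(C)C(C)(C)C)[C@H]12 | intermediate
18 | 2α,19-diol (terminal alkyne, 6α-OSiMe2t-Bu) | OC[C@@]1(C)C[C@H](O)C[C@]2(C)C(CCC#C)=C(C)C[C@H](O[Si](C)(C)C(C)(C)C)[C@H]12 | intermediate
19 | 19-acetate with free 2α-OH | CC(=O)OC[C@@]1(C)C[C@H](O)C[C@]2(C)C(CCC#C)=C(C)C[C@H](O[Si](C)(C)C(C)(C)C)[C@H]12 | intermediate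
20 | 19-acetate 2α-triethylsilyl ether | CC(=O)OC[C@@]1(C)C[C@H](O[Si](CC)(CC)CC)C[C@]2(C)C(CCC#C)=C(C)C[C@H](O[Si](C)(C)C(C)(C)C)[C@H]12 | intermediate
21 | tert-butyl cycloprop-2-ene-1-carboxylate carrying the decalinylethyl group on C13 (epimers at C14) | CC(=O)OC[C@@]1(C)C[C@H](O[Si](CC)(CC)CC)C[C@]2(C)C(CCC3=CC3C(=O)OC(C)(C)C)=C(C)C[C@H](O[Si](C)(C)C(C)(C)C)[C@H]12 | intermediate
22 | bis-silylated butenolide (2α-OSiEt3, 6α-OSiMe2t-Bu) | CC(=O)OC[C@@]1(C)C[C@H](O[Si](CC)(CC)CC)C[C@]2(C)C(CCC3=CC(=O)OC3)=C(C)C[C@H](O[Si](C)(C)C(C)(C)C)[C@H]12 | intermediate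
23 | 19-acetoxy-2α,6α-dihydroxy-5β-labda-8,13-dien-15,16-olide (CNP0201970.1) | CC(=O)OC[C@@]1(C)C[C@H](O)C[C@]2(C)C(CCC3=CC(=O)OC3)=C(C)C[C@H](O)[C@H]12 | target

Total step count: 15. Longest linear sequence: 15 steps (1 to 23 through steps 1–15); compounds 3, 9 and 13 are purchased and enter in steps 2, 6 and 8.

Steps most likely to fail

Step 14 (key step). The gold carbenoid may be intercepted by the tetrasubstituted C8=C9 alkene (intramolecular cyclopropanation), the cyclopropene may open toward the C13 carbenoid, or it may oligomerise before the ester oxygen closes the ring. The fallback sets out from 20 and comes back at 22. Anti-Markovnikov hydroboration of the terminal alkyne of 20 with dicyclohexylborane and oxidation with NaBO3 should give the aldehyde F1. Condensation of F1 with glyoxylic acid monohydrate and morpholine (dioxane, 60 °C; enamine aldol, then dehydration) should give the 5-hydroxybutenolide F2, in which the ring again closes by addition of the carboxyl oxygen to C16, now an aldehyde carbon. NaBH4 (MeOH, 0 °C, then dilute acid) should reduce the lactol of F2 to the butenolide 22.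

Step 8. The conjugate addition has to build a quaternary carbon next to the ring fusion, so transfer of the silylmethyl group may be slow, 1,2-addition or γ-deprotonation of the enone may compete, or facial selectivity may be poor. The fallback sets out from 12 and comes back at 17. Benzophenone-sensitised photoaddition of methanol (MeOH, hν 350 nm), a Giese-type addition of the hydroxymethyl radical to the β-carbon that should again occur anti to the C5–C6 bond, should give the hydroxy ketone F3. Its alkynyl silyl group is removed with K2CO3 in MeOH to give 17.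

Step 2. Regio- or enantiocontrol may erode with the methyl-substituted diene, or the diene may lose its silyl group (Mukaiyama–Michael pathway) before the second bond closes. The fallback sets out from 2 and 3 and comes back at 5. BF3·OEt2-promoted cycloaddition (CH2Cl2, −78 °C), which keeps the Lewis-acid-controlled regiochemistry, should give racemic material, that is 4 together with its enantiomer F4. Reduction as in step 3 should give 5 together with its enantiomer F5. Kinetic resolution with Burkholderia cepacia lipase and vinyl acetate (tert-butyl methyl ether, rt) should acetylate the (6R)-alcohol F5 to the acetate F6, following the usual empirical preference of lipases for the R-carbinol whose larger substituent has the higher priority. This leaves 5, which is separated by chromatography.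

Further compounds

F1 | step 14 | aldehyde: 20 with the C9 side chain CH2CH2CH2CHO | CC(=O)OC[C@@]1(C)C[C@H](O[Si](CC)(CC)CC)C[C@]2(C)C(CCCC=O)=C(C)C[C@H](O[Si](C)(C)C(C)(C)C)[C@H]12
F2 | step 14 | 5-hydroxybutenolide: 22 with OH on C16 (epimers) | CC(=O)OC[C@@]1(C)C[C@H](O[Si](CC)(CC)CC)C[C@]2(C)C(CCC3=CC(=O)OC3O)=C(C)C[C@H](O[Si](C)(C)C(C)(C)C)[C@H]12
F3 | step 8 | 19-hydroxy-2-ketone still carrying the alkynyl trimethylsilyl group | OC[C@@]1(C)CC(=O)C[C@]2(C)C(CCC#C[Si](C)(C)C)=C(C)C[C@H](O[Si](C)(C)C(C)(C)C)[C@H]12
F4 | step 2 | enantiomer of 4 | C[C@H]1C=C(O[Si](C(C)C)(C(C)C)C(C)C)C[C@@]2(C)C(=O)C(C)=CC(=O)[C@@H]12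
F5 | step 2 | enantiomer of 5 | C[C@H]1C=C(O[Si](C(C)C)(C(C)C)C(C)C)C[C@@]2(C)C(=O)C(C)=C[C@@H](O)[C@@H]12
F6 | step 2 | 6-O-acetate of the enantiomer of 5 | C[C@H]1C=C(O[Si](C(C)C)(C(C)C)C(C)C)C[C@@]2(C)C(=O)C(C)=C[C@@H](OC(C)=O)[C@@H]12
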